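Numbering follows germacrane: C1 ketone, C2=C3 enol-ether bond, C4=C5 Z-olefin, C6 acyloxy carbon, C7/C8 lactone carbons, C9 methylene, C10 quaternary ether carbon. Ring A is the furanone (O, C10, C1, C2, C3), ring B the lactone, ring C the ten-membered carbocycle.
Cuts: O6–acyl (esterification), C4=C5 (ring-closing metathesis), C7–C8 with O8–C12 (allylboration/lactonisation), then ring A back to the oxirane O–C1–C10 of an acyl allene oxide, and from there to allenyl ketone 10.
Enabling feature: ring A, O–C10(CH3)(CH2)–C1(=O)–C2H=C3, is the valence isomer, larger by two atoms, of a methyleneoxirane whose exocyclic C1=C2 bond carries the C3 ketone cis to C10. Release of the oxirane strain makes the tertiary C10–O bond.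
Forward order: three-membered ring to ring A (step 8), ring B (step 15), ring C (step 16), ester last (step 20). There are three fragments: C1–C4/C8–C10, C5–C7/C11–C13, and the epoxy acid.
Stereochemistry: C10 comes from a transfer hydrogenation, relayed by an anti-SN2' step into an allene axis and from there into ring A. C6 comes from a Sharpless kinetic resolution, C7/C8 from a chair allylboration steered by C6, Z-C4=C5 from the ring, and C2'/C3' from a Sharpless epoxidation.

Key step: step 8

Assumption: the SMILES of the acyl group is read as (2S,3R)-2,3-dimethyloxirane-2-carboxylate with the two methyl groups cis (tiglate geometry), so the acid is made from (E)-2-methylbut-2-en-1-ol.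

Step 1
Reactants: 1 tert-butyl(but-3-yn-1-yloxy)dimethylsilane; 2 2-chloro-N-methoxy-N-methylacetamide
Product: 4 1-chloro-6-[(tert-butyldimethylsilyl)oxy]hex-3-yn-2-one, via lithium acetylide 3 (not isolated)
Conditions: n-BuLi, THF, −78 °C; then 2, −78 to 0 °C; aq. NH4Cl
Reagents that add atoms: none
Why: Weinreb ketone synthesis, in which the acetylide adds once and the chelated adduct collapses only on work-up, so the chloromethyl ynone should form without over-addition (no stereocentre).

Step 2
Reactants: 4 1-chloro-6-[(tert-butyldimethylsilyl)oxy]hex-3-yn-2-one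
Product: 5 (2S)-1-chloro-6-[(tert-butyldimethylsilyl)oxy]hex-3-yn-2-ol
Conditions: Ru[(R,R)-TsDPEN](p-cymene) (1 mol %), i-PrOH, rt
Reagents that add atoms: none
Why: Noyori-type asymmetric transfer hydrogenation of an alkynyl ketone, in which the alkyne takes the place of the aryl group in the six-membered hydride-transfer transition state, so the (R,R)-catalyst should give the (S)-chlorohydrin (C2) and leave the triple bond and the C–Cl bond untouched.

Step 3
Reactants: 5 (2S)-1-chloro-6-[(tert-butyldimethylsilyl)oxy]hex-3-yn-2-ol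
Product: 6 (2S)-2-{4-[(tert-butyldimethylsilyl)oxy]but-1-yn-1-yl}oxirane
Conditions: K2CO3, MeOH, 0 °C to rt
Reagents that add atoms: none
Why: Intramolecular Williamson closure of a chlorohydrin (3-exo-tet at the CH2Cl carbon), which does not touch the C2–O bond and so keeps the C2 configuration.

Step 4
Reactants: 6 (2S)-2-{4-[(tert-butyldimethylsilyl)oxy]but-1-yn-1-yl}oxirane
Product: 7 (aR)-6-[(tert-butyldimethylsilyl)oxy]-4-methylhexa-2,3-dien-1-ol
Conditions: MeMgBr, CuBr (5 mol %), P(OEt)3 (10 mol %), THF, −40 °C; aq. NH4Cl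
Reagents that add atoms: methylmagnesium bromide C[Mg]Br
Why: Copper-catalysed anti-SN2' substitution of a propargylic oxirane, in which methyl enters at C10 anti to the departing C2–O bond, so the C2 centre is converted into the (aR) allene axis while the phosphite suppresses racemisation of the allene by the cuprate.

Step 5
Reactants: 7 (aR)-6-[(tert-butyldimethylsilyl)oxy]-4-methylhexa-2,3-dien-1-ol
Product: 8 (aR)-6-[(tert-butyldimethylsilyl)oxy]-4-methylhexa-2,3-dienal
Conditions: MnO2, CH2Cl2, rt
Reagents that add atoms: none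
Why: Manganese dioxide oxidation of an allenylic (allylic-type) primary alcohol under neutral conditions, which should leave the allene axis and the silyl ether intact.

Step 6
Reactants: 8 (aR)-6-[(tert-butyldimethylsilyl)oxy]-4-methylhexa-2,3-dienal
Product: 9 (aR)-8-[(tert-butyldimethylsilyl)oxy]-2,6-dimethylocta-1,4,5-trien-3-ol (both C3 epimers)
Conditions: isopropenylmagnesium bromide, THF, −78 °C; aq. NH4Cl
Reagents that add atoms: isopropenylmagnesium bromide C=C(C)[Mg]Br
Why: 1,2-Addition of a vinyl Grignard reagent to the aldehyde forms the C3–C4 bond, and the mixture at the carbinol carbon C3 is of no consequence because C3 is oxidised in the next step.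

Step 7
Reactants: 9 (aR)-8-[(tert-butyldimethylsilyl)oxy]-2,6-dimethylocta-1,4,5-trien-3-ol
Product: 10 (aR)-8-[(tert-butyldimethylsilyl)oxy]-2,6-dimethylocta-1,4,5-trien-3-one
Conditions: MnO2, CH2Cl2, rt
Reagents that add atoms: none
Why: Manganese dioxide oxidation of a doubly activated (allylic and allenylic) secondary alcohol, chosen because it is neutral and so avoids both acid-induced Nazarov cyclisation and base-induced loss of the axis.

Step 8
Reactants: 10 (aR)-8-[(tert-butyldimethylsilyl)oxy]-2,6-dimethylocta-1,4,5-trien-3-one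
Product: 12 (2R)-2-{2-[(tert-butyldimethylsilyl)oxy]ethyl}-2-methyl-5-(prop-1-en-2-yl)furan-3(2H)-one, via allene oxide 11 (not isolated)
Conditions: DMDO (1.1 equiv, acid-free acetone solution), CH2Cl2, −40 to 0 °C
Reagents that add atoms: dimethyldioxirane CC1(C)OO1
Why: Proposed new method: DMDO should epoxidise the only electron-rich π bond of 10, the distal C1=C10 bond of the allene (C1=C2 and C4=CH2 are both conjugated with the C3 ketone), from the side of H-2, that is anti to the acyl group lying in the plane of this π bond, giving the (E)-alkylidene oxirane 11 with C10 cis to the acyl group. The strained oxirane O–C1–C10 then grows by two atoms: an in-plane lone pair of the C3 carbonyl oxygen displaces the oxirane oxygen at tertiary C10 with inversion (5-endo-tet with respect to the oxirane, since C1 and C10 both end up in the new ring), the oxirane oxygen stays on C1 and becomes the C1 ketone, and C2=C3 emerges as the enol-ether bond. The closest known reaction types are the allene oxide to cyclopentenone rearrangement of vinylallene oxides, the Cloke–Wilson ring expansion of acylcyclopropanes (11 is the valence isomer of the 2-acylcyclopropanone made of C1, C2 and C10), and the dioxirane-induced oxidative cyclisation of allenyl alcohols and acids. C10 is the only new stereocentre and is controlled by the allene axis: its methyl and CH2 groups stand above and below the plane in which both C–O bonds are made and broken, no rotation about C1–C10 is needed, and (aR)-10 maps onto (R)-C10. The step needs chemoselectivity for one of three C=C bonds (secured by conjugation of the other two), a single epoxidation (C1=C2 of 11 is deactivated by the acyl group and the intramolecular closure should be fast), and closure faster than opening to the planar oxyallyl cation, which low temperature, the weakly polar co-solvent and the absence of acid should favour.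

Step 9
Reactants: 12 (2R)-2-{2-[(tert-butyldimethylsilyl)oxy]ethyl}-2-methyl-5-(prop-1-en-2-yl)furan-3(2H)-one
Product: 13 (2R)-2-(2-hydroxyethyl)-2-methyl-5-(prop-1-en-2-yl)furan-3(2H)-one
Conditions: HF·pyridine, THF, 0 °C
Reagents that add atoms: none
Why: Fluoride-mediated cleavage of a primary silyl ether under weakly acidic conditions, which the non-enolisable furanone and its quaternary C10 should tolerate.

Step 10
Reactants: 13 (2R)-2-(2-hydroxyethyl)-2-methyl-5-(prop-1-en-2-yl)furan-3(2H)-one
Product: 14 [(2R)-2-methyl-3-oxo-5-(prop-1-en-2-yl)-2,3-dihydrofuran-2-yl]acetaldehyde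
Conditions: Dess–Martin periodinane, CH2Cl2, 0 °C to rt
Reagents that add atoms: none
Why: Dess–Martin oxidation, chosen because it is free of base, so the aldehyde, whose β-carbon C10 carries the furanone oxygen, should not undergo β-elimination.

Step 11
Reactants: 15 methyl propiolate; 16 acrolein
Product: 18 methyl 4-hydroxyhex-5-en-2-ynoate (racemic), via lithium propiolate 17 (not isolated)
Conditions: n-BuLi, THF, −78 °C; then 16, −78 °C; aq. NH4Cl
Reagents that add atoms: none
Why: 1,2-Addition of a lithium acetylide to an enal at low temperature forms the C6–C7 bond (racemic at C6, resolved in the next step).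

Step 12
Reactants: 18 methyl 4-hydroxyhex-5-en-2-ynoate (racemic)
Product: 19 methyl (4R)-4-hydroxyhex-5-en-2-ynoate
Conditions: Ti(Oi-Pr)4 (10 mol %), D-(−)-DIPT (15 mol %), t-BuOOH (0.6 equiv), 4 Å MS, CH2Cl2, −20 °C
Reagents that add atoms: none
Why: Sharpless kinetic resolution of a secondary 1-alken-3-ol, in which the D-(−)-tartrate catalyst should epoxidise the (S)-enantiomer much faster, so the (R)-alcohol, which carries the C6 configuration of the target, remains.

Step 13
Reactants: 19 methyl (4R)-4-hydroxyhex-5-en-2-ynoate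
Product: 20 methyl (4R)-4-[(tert-butyldimethylsilyl)oxy]hex-5-en-2-ynoate
Conditions: TBSCl, imidazole, DMF, rt
Reagents that add atoms: tert-butyldimethylsilyl chloride CC(C)(C)[Si](C)(C)Cl
Why: Standard imidazole-promoted silylation, which masks O6 for the hydride step and later serves as the large group that steers the allylboration.

Step 14
Reactants: 20 methyl (4R)-4-[(tert-butyldimethylsilyl)oxy]hex-5-en-2-ynoate
Product: 22 methyl (2Z,4R)-4-[(tert-butyldimethylsilyl)oxy]-2-[(4,4,5,5-tetramethyl-1,3,2-dioxaborolan-2-yl)methyl]hexa-2,5-dienoate (C6 cis to the ester and trans to CH2B), via vinylalane 21 (not isolated)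
Conditions: DIBAL-H, HMPA, THF, 0 °C; then ICH2Bpin, 0 °C to rt
Reagents that add atoms: 2-(iodomethyl)-4,4,5,5-tetramethyl-1,3,2-dioxaborolane ICB1OC(C)(C)C(C)(C)O1
Why: Conjugate syn-hydroalumination of an alkynoate by the DIBAL-H/HMPA complex puts H on C7 and Al on C11 on the same side, and alkylation of the α-alumino acrylate with the iodomethylboronate with retention fixes the olefin geometry of the 2-alkoxycarbonyl allylboronate.

Step 15
Reactants: 14 [(2R)-2-methyl-3-oxo-5-(prop-1-en-2-yl)-2,3-dihydrofuran-2-yl]acetaldehyde; 22 methyl (2Z,4R)-4-[(tert-butyldimethylsilyl)oxy]-2-[(4,4,5,5-tetramethyl-1,3,2-dioxaborolan-2-yl)methyl]hexa-2,5-dienoate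
Product: 24 (4R,5S)-4-{(1R)-1-[(tert-butyldimethylsilyl)oxy]prop-2-en-1-yl}-3-methylidene-5-{[(2R)-2-methyl-3-oxo-5-(prop-1-en-2-yl)-2,3-dihydrofuran-2-yl]methyl}oxolan-2-one (trans-lactone), via homoallylic borate 23 (not isolated)
Conditions: Sc(OTf)3 (10 mol %), toluene, rt
Reagents that add atoms: none
Why: Lewis acid-catalysed type-one allylboration through a closed Zimmerman–Traxler chair, in which the C6 substituent trans to CH2B sits equatorial and gives the anti adduct (hence the trans C7/C8 lactone after the borate attacks the ester, 5-exo-trig), while A(1,3) strain with the cis ester holds H-6 in the olefin plane so that the aldehyde should approach C7 anti to the bulky silyloxy group and set 7R,8S from 6R.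

Step 16
Reactants: 24 trans-lactone diene
Product: 25 (6R,7R,8S,10R)-6-[(tert-butyldimethylsilyl)oxy]-1-oxo-3,10-epoxygermacra-2,4(Z),11(13)-trien-12,8-olide
Conditions: second-generation Hoveyda–Grubbs catalyst (10 mol %), toluene (1 mM), 100 °C
Reagents that add atoms: none
Why: Ring-closing metathesis between the C5 vinyl group and the isopropenyl group on C3 closes ring C, a reaction type known for isopropenyl furanones, and only the Z olefin should fit into the ten-membered ring because C3 is held in the planar furanone, while the electron-poor methylidene lactone stays a spectator.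

Step 17
Reactants: 25 silyl ether of the macrocycle
Product: 26 (6R,7S,8S,10R)-6-hydroxy-1-oxo-3,10-epoxygermacra-2,4(Z),11(13)-trien-12,8-olide (same spatial arrangement as in 25; the C7 descriptor changes by priority only)
Conditions: HF·pyridine, pyridine, THF, 0 °C to rt
Reagents that add atoms: none
Why: Buffered fluoride cleavage of the secondary allylic silyl ether avoids the basic conditions under which the methylidene lactone would add nucleophiles or the lactone would migrate to O6.

Step 18
Reactants: 27 (E)-2-methylbut-2-en-1-ol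
Product: 28 [(2R,3R)-2,3-dimethyloxiran-2-yl]methanol
Conditions: Ti(Oi-Pr)4 (5 mol %), D-(−)-DET (6 mol %), t-BuOOH, 4 Å MS, CH2Cl2, −20 °C
Reagents that add atoms: tert-butyl hydroperoxide CC(C)(C)OO
Why: Sharpless asymmetric epoxidation, in which the D-(−)-tartrate should give the (2R,3R)-epoxy alcohol (the L-(+)-tartrate gives 2S,3S with E-allylic alcohols of this substitution pattern) and the syn oxygen transfer keeps the two methyl groups cis.

Step 19
Reactants: 28 [(2R,3R)-2,3-dimethyloxiran-2-yl]methanol
Product: 29 (2S,3R)-2,3-dimethyloxirane-2-carboxylic acid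
Conditions: RuCl3 (2 mol %), NaIO4, MeCN/EtOAc/H2O, 0 °C to rt
Reagents that add atoms: water O
Why: Ruthenium tetroxide-catalysed oxidation of a 2,3-epoxy alcohol to the epoxy acid breaks no bond at either stereocentre (the C2 descriptor changes by priority only).

Step 20
Reactants: 26 macrocyclic C6 alcohol; 29 (2S,3R)-2,3-dimethyloxirane-2-carboxylic acid
Product: 31 target CNP0258430.2 (6-O-[(2S,3R)-2,3-dimethyloxirane-2-carbonyl] derivative of 26), via O-acylisourea 30 (not isolated)
Conditions: DCC, DMAP (20 mol %), CH2Cl2, 0 °C to rt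
Reagents that add atoms: none
Why: Steglich esterification acylates O6 with retention at C6 under neutral conditions that the epoxide, the furanone and the methylidene lactone should survive.

Compound list
1 | tert-butyl(but-3-yn-1-yloxy)dimethylsilane | C#CCCO[Si](C)(C)C(C)(C)C | starting material
2 | 2-chloro-N-methoxy-N-methylacetamide | CON(C)C(=O)CCl | starting material
3 | lithium acetylide of 1 | [Li]C#CCCO[Si](C)(C)C(C)(C)C | intermediate
4 | 1-chloro-6-[(tert-butyldimethylsilyl)oxy]hex-3-yn-2-one | ClCC(=O)C#CCCO[Si](C)(C)C(C)(C)C | intermediate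
5 | (2S)-1-chloro-6-[(tert-butyldimethylsilyl)oxy]hex-3-yn-2-ol | CC(C)(C)[Si](C)(C)OCCC#C[C@H](O)CCl | intermediate
6 | (2S)-2-{4-[(tert-butyldimethylsilyl)oxy]but-1-yn-1-yl}oxirane | CC(C)(C)[Si](C)(C)OCCC#C[C@H]1CO1 | intermediate
7 | (aR)-6-[(tert-butyldimethylsilyl)oxy]-4-methylhexa-2,3-dien-1-ol | OCC([H])=[C@]=C(C)CCO[Si](C)(C)C(C)(C)C | intermediate
8 | (aR)-6-[(tert-butyldimethylsilyl)oxy]-4-methylhexa-2,3-dienal | O=CC([H])=[C@]=C(C)CCO[Si](C)(C)C(C)(C)C | intermediate
9 | (aR)-8-[(tert-butyldimethylsilyl)oxy]-2,6-dimethylocta-1,4,5-trien-3-ol (C3 epimers) | C=C(C)C(O)C([H])=[C@]=C(C)CCO[Si](C)(C)C(C)(C)C | intermediate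
10 | (aR)-8-[(tert-butyldimethylsilyl)oxy]-2,6-dimethylocta-1,4,5-trien-3-one | C=C(C)C(=O)C([H])=[C@]=C(C)CCO[Si](C)(C)C(C)(C)C | intermediate
11 | (1E)-1-[(3S)-3-{2-[(tert-butyldimethylsilyl)oxy]ethyl}-3-methyloxiran-2-ylidene]-3-methylbut-3-en-2-one (allene oxide) | C=C(C)C(=O)/C=C1/O[C@@]1(C)CCO[Si](C)(C)C(C)(C)C | intermediate
12 | (2R)-2-{2-[(tert-butyldimethylsilyl)oxy]ethyl}-2-methyl-5-(prop-1-en-2-yl)furan-3(2H)-one | CC(C)(C)[Si](C)(C)OCC[C@@]1(C)OC(=CC1=O)C(C)=C | intermediate
13 | (2R)-2-(2-hydroxyethyl)-2-methyl-5-(prop-1-en-2-yl)furan-3(2H)-one | OCC[C@@]1(C)OC(=CC1=O)C(C)=C | intermediate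
14 | [(2R)-2-methyl-3-oxo-5-(prop-1-en-2-yl)-2,3-dihydrofuran-2-yl]acetaldehyde | O=CC[C@@]1(C)OC(=CC1=O)C(C)=C | intermediate
15 | methyl propiolate | C#CC(=O)OC | starting material
16 | acrolein | C=CC=O | starting material
17 | lithium acetylide of methyl propiolate | [Li]C#CC(=O)OC | intermediate
18 | methyl 4-hydroxyhex-5-en-2-ynoate (racemic) | C=CC(O)C#CC(=O)OC | intermediate
19 | methyl (4R)-4-hydroxyhex-5-en-2-ynoate | C=C[C@@H](O)C#CC(=O)OC | intermediate
20 | methyl (4R)-4-[(tert-butyldimethylsilyl)oxy]hex-5-en-2-ynoate | C=C[C@@H](O[Si](C)(C)C(C)(C)C)C#CC(=O)OC | intermediate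
21 | methyl (4R)-4-[(tert-butyldimethylsilyl)oxy]-2-(diisobutylalumanyl)hexa-2,5-dienoate (H-7 cis to Al) | C=C[C@@H](O[Si](C)(C)C(C)(C)C)/C=C(\C(=O)OC)[Al](CC(C)C)CC(C)C | intermediate
22 | methyl (2Z,4R)-4-[(tert-butyldimethylsilyl)oxy]-2-[(4,4,5,5-tetramethyl-1,3,2-dioxaborolan-2-yl)methyl]hexa-2,5-dienoate | C=C[C@@H](O[Si](C)(C)C(C)(C)C)/C=C(\C(=O)OC)CB1OC(C)(C)C(C)(C)O1 | intermediate
23 | O8-pinacol borate of the anti hydroxy ester (6R,7R,8S,10R; open form of 24) | COC(=O)C(=C)[C@H]([C@@H](OB1OC(C)(C)C(C)(C)O1)C[C@@]2(C)OC(=CC2=O)C(C)=C)[C@H](O[Si](C)(C)C(C)(C)C)C=C | intermediate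
24 | (4R,5S)-4-{(1R)-1-[(tert-butyldimethylsilyl)oxy]prop-2-en-1-yl}-3-methylidene-5-{[(2R)-2-methyl-3-oxo-5-(prop-1-en-2-yl)-2,3-dihydrofuran-2-yl]methyl}oxolan-2-one | C=C1C(=O)O[C@@H](C[C@@]2(C)OC(=CC2=O)C(C)=C)[C@@H]1[C@H](O[Si](C)(C)C(C)(C)C)C=C | intermediate
25 | (6R,7R,8S,10R)-6-[(tert-butyldimethylsilyl)oxy]-1-oxo-3,10-epoxygermacra-2,4(Z),11(13)-trien-12,8-olide | C=C1C(=O)O[C@H]2C[C@@]3(C)OC(=CC3=O)/C(C)=C\[C@@H](O[Si](C)(C)C(C)(C)C)[C@H]12 | intermediate
26 | (6R,7S,8S,10R)-6-hydroxy-1-oxo-3,10-epoxygermacra-2,4(Z),11(13)-trien-12,8-olide | C=C1C(=O)O[C@H]2C[C@@]3(C)OC(=CC3=O)/C(C)=C\[C@@H](O)[C@H]12 | intermediate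
27 | (E)-2-methylbut-2-en-1-ol | C/C=C(\C)CO | starting material
28 | [(2R,3R)-2,3-dimethyloxiran-2-yl]methanol | OC[C@@]1(C)O[C@@H]1C | intermediate
29 | (2S,3R)-2,3-dimethyloxirane-2-carboxylic acid | OC(=O)[C@@]1(C)O[C@@H]1C | intermediate
30 | O-acylisourea from 29 and DCC | C1CCCCC1N=C(NC2CCCCC2)OC(=O)[C@@]3(C)O[C@@H]3C | intermediate
31 | CNP0258430.2 | C=C1C(=O)O[C@H]2C[C@@]3(C)OC(=CC3=O)/C(C)=C\[C@@H](OC(=O)[C@@]3(C)O[C@@H]3C)[C@H]12 | target

Total steps: 20. Longest linear sequence: 14 steps (steps 1–10, 15, 16, 17, 20).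

Steps most likely to fail

Step 8. Three things may go wrong. The allene oxide may be epoxidised a second time before it closes. It may open to the planar oxyallyl cation, so that the axis is not transferred cleanly to C10. Traces of acid may trigger Nazarov cyclisation of the allenyl vinyl ketone.
The fallback uses known chemistry only, sets out from 1 and returns at 12. It fixes the C10–O bond first and never breaks it.
- Zirconium-catalysed carboalumination of 1 (AlMe3, Cp2ZrCl2, CH2Cl2; then paraformaldehyde) gives (E)-5-[(tert-butyldimethylsilyl)oxy]-3-methylpent-2-en-1-ol F1.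
- Sharpless epoxidation with D-(−)-DET gives [(2R,3R)-3-{2-[(tert-butyldimethylsilyl)oxy]ethyl}-3-methyloxiran-2-yl]methanol F2.
- PPh3/CCl4 converts it into (2S,3R)-2-(chloromethyl)-3-{2-[(tert-butyldimethylsilyl)oxy]ethyl}-3-methyloxirane F3.
- Base-induced double elimination (n-BuLi, THF, −40 °C) gives (3R)-5-[(tert-butyldimethylsilyl)oxy]-3-methylpent-1-yn-3-ol F4 with retention at C10.
- The dianion of F4 adds to methacrolein to give (6R)-8-[(tert-butyldimethylsilyl)oxy]-2,6-dimethyloct-1-en-4-yne-3,6-diol F5.
- MnO2 oxidises F5 to (6R)-8-[(tert-butyldimethylsilyl)oxy]-6-hydroxy-2,6-dimethyloct-1-en-4-yn-3-one F6.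
- Gold-catalysed cycloisomerisation of this γ-hydroxy ynone ((4-CF3C6H4)3PAuCl, AgOTf, toluene, rt) gives 12.

Step 16. Initiation at the conjugated 1,1-disubstituted olefin may be slow, the vinyl group may oligomerise, and closure across the rigid trans-lactone may be disfavoured by strain.
The fallback inverts the order of ring formation, sets out from 14 and 22 and returns at 25.
- The two are combined without Lewis acid (toluene, 60 °C) and worked up with aqueous NaHCO3, so that the open methyl (6R,7R,8S,10R)-anti-hydroxy ester F9 is isolated.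
- The more flexible diene is closed by metathesis to the macrocyclic hydroxy ester F10.
- A catalytic amount of p-TsOH (CH2Cl2, rt) then closes ring B to 25.

Step 15. The ester-deactivated boronate may add so slowly that Lewis acid-induced β-elimination of the furanone oxygen from 14 competes, and selection between the two faces of C7 may be incomplete.
The fallback changes the oxidation level of the nucleophile, sets out from 22 and returns at 24.
- DIBAL-H (CH2Cl2, −78 °C) reduces the ester to the (Z)-2-(hydroxymethyl)allylboronate F7.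
- F7 is a far stronger nucleophile and should add to 14 at or below rt without catalyst through the same chair, giving the anti 2-methylidene-1,4-diol F8 after aqueous work-up.
- MnO2 (CH2Cl2) then oxidises the allylic primary alcohol selectively and carries the resulting lactol on to lactone 24.

Further compounds
F1 | step 8 | (E)-5-[(tert-butyldimethylsilyl)oxy]-3-methylpent-2-en-1-ol | OC/C=C(\C)CCO[Si](C)(C)C(C)(C)C
F2 | step 8 | [(2R,3R)-3-{2-[(tert-butyldimethylsilyl)oxy]ethyl}-3-methyloxiran-2-yl]methanol | OC[C@H]1O[C@]1(C)CCO[Si](C)(C)C(C)(C)C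
F3 | step 8 | (2S,3R)-2-(chloromethyl)-3-{2-[(tert-butyldimethylsilyl)oxy]ethyl}-3-methyloxirane | ClC[C@H]1O[C@]1(C)CCO[Si](C)(C)C(C)(C)C
F4 | step 8 | (3R)-5-[(tert-butyldimethylsilyl)oxy]-3-methylpent-1-yn-3-ol | CC(C)(C)[Si](C)(C)OCC[C@@](C#C)(C)O
F5 | step 8 | (6R)-8-[(tert-butyldimethylsilyl)oxy]-2,6-dimethyloct-1-en-4-yne-3,6-diol | CC(C)(C)[Si](C)(C)OCC[C@@](C#CC(O)C(C)=C)(C)O
F6 | step 8 | (6R)-8-[(tert-butyldimethylsilyl)oxy]-6-hydroxy-2,6-dimethyloct-1-en-4-yn-3-one | CC(C)(C)[Si](C)(C)OCC[C@@](C#CC(=O)C(C)=C)(C)O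
F7 | step 15 | (Z)-2-(hydroxymethyl)allylboronate | C=C[C@@H](O[Si](C)(C)C(C)(C)C)/C=C(\CO)CB1OC(C)(C)C(C)(C)O1
F8 | step 15 | anti 2-methylidene-1,4-diol | OCC(=C)[C@H]([C@@H](O)C[C@@]1(C)OC(=CC1=O)C(C)=C)[C@H](O[Si](C)(C)C(C)(C)C)C=C
F9 | step 16 | methyl (6R,7R,8S,10R)-anti-hydroxy ester | COC(=O)C(=C)[C@H]([C@@H](O)C[C@@]1(C)OC(=CC1=O)C(C)=C)[C@H](O[Si](C)(C)C(C)(C)C)C=C
F10 | step 16 | macrocyclic hydroxy ester | COC(=O)C(=C)[C@@H]1[C@@H](O)C[C@@]2(C)OC(=CC2=O)/C(C)=C\[C@H]1O[Si](C)(C)C(C)(C)C
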